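**Retrosynthetic overview**

1. Both stereocentres are R and each carries CH2OAc, one three-carbon arm and the shared C3 linker, so the target is cut back to the C2-symmetric bis-allyl diacetate 8.
2. Arms: the butenolide arm comes from hydroboration/B-alkyl Suzuki coupling of one allyl group with 3-bromofuran-2(5H)-one; the Z-allylic alcohol arm comes from one-carbon truncation of the other allyl group and a nickel-catalysed reductive alkyl–alkenyl coupling with the (Z)-iodide 12.
3. Key step: 8 goes back to heptanedial by a two-fold enantioselective enamine radical-cation (SOMO) α-allylation, which forms both C–C bonds at the stereocentres and sets both configurations in one radical operation; heptanedial comes from cycloheptene.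
4. Rings: no ring is built; the only ring (the butenolide) is bought intact and attached in the last step.

Assumption: (2Z)-3-iodo-2-methylprop-2-en-1-ol (12) and 3-bromofuran-2(5H)-one (14) are bought as catalogue compounds.

**Route**

Step 1
Reactants: 1 cycloheptene
Product: 3 heptanedial, via cycloheptene ozonide 2 (not isolated)
Conditions: O3, CH2Cl2, −78 °C; then PPh3, −78 °C to rt; used crude at once
Reagents that add atoms: ozone, [O-][O+]=O
Why: Criegee ozonolysis cleaves the ring alkene and PPh3 reduces the ozonide to the dialdehyde without over-oxidation; no stereocentre is formed.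

Step 2
Reactants: 3 heptanedial; 4 allyltrimethylsilane
Product: 7 (2R,6R)-2,6-bis(prop-2-en-1-yl)heptane-1,7-diol, via mono-allyl dialdehyde 5 (not isolated), via bis-allyl dialdehyde 6 (not isolated)
Conditions: (2S,5S)-5-benzyl-2-tert-butyl-3-methylimidazolidin-4-one trifluoroacetate (40 mol %), (NH4)2Ce(NO3)6 (5 equiv), NaHCO3 (3 equiv), H2O (4 equiv), 4 (6 equiv), DME, −20 °C, 3 added over 6 h, 24 h; then NaBH4, EtOH/CH2Cl2, 0 °C
Reagents that add atoms: none
Why: Two-directional organo-SOMO α-allylation, in which each aldehyde forms an enamine that (NH4)2Ce(NO3)6 oxidises to a 3π-electron radical cation lying away from the tert-butyl group, the allylsilane adds on the face anti to the benzyl group, and a second oxidation with loss of silyl gives the α-allyl aldehyde, so the (2S,5S)-catalyst sets R at C2 and at C6 independently (the sense is derived from this steric model; two-fold catalyst control drives the C2 isomer to very high ee, and the minor meso isomer is removed by HPLC at 7), while immediate NaBH4 reduction prevents epimerisation.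

Step 3
Reactants: 7 (2R,6R)-2,6-bis(prop-2-en-1-yl)heptane-1,7-diol
Product: 8 (2R,6R)-2,6-bis(prop-2-en-1-yl)heptane-1,7-diyl diacetate
Conditions: Ac2O, pyridine, DMAP (cat.), CH2Cl2, 0 °C to rt
Reagents that add atoms: acetic anhydride, CC(=O)OC(C)=O
Why: DMAP-catalysed acylation of both primary alcohols installs the two acetates of the target; the stereocentres are not touched.

Step 4
Reactants: 8 (2R,6R)-2,6-bis(prop-2-en-1-yl)heptane-1,7-diyl diacetate
Product: 10 (2R,6R)-2-(2-hydroxyethyl)-6-(prop-2-en-1-yl)heptane-1,7-diyl diacetate, via mono-ozonide 9 (not isolated)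
Conditions: O3 (1.0 equiv, titrated solution), CH2Cl2, −78 °C; then NaBH4, MeOH, −78 to 0 °C; recovered 8 recycled
Reagents that add atoms: ozone, [O-][O+]=O
Why: Ozonolysis with a limiting charge of ozone and hydride reduction of the ozonide removes one carbon from one allyl group to give the 2-hydroxyethyl arm; the two allyl groups of C2-symmetric 8 are homotopic, so either one gives the same compound, and the yield is statistical (at most about 50 % per pass).

Step 5
Reactants: 10 (2R,6R)-2-(2-hydroxyethyl)-6-(prop-2-en-1-yl)heptane-1,7-diyl diacetate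
Product: 11 (2R,6R)-2-(2-bromoethyl)-6-(prop-2-en-1-yl)heptane-1,7-diyl diacetate
Conditions: CBr4, PPh3, CH2Cl2, 0 °C
Reagents that add atoms: carbon tetrabromide, BrC(Br)(Br)Br
Why: The Appel reaction converts the primary alcohol into the bromide under neutral conditions that spare the acetates and the alkene.

Step 6
Reactants: 11 (2R,6R)-2-(2-bromoethyl)-6-(prop-2-en-1-yl)heptane-1,7-diyl diacetate; 12 (2Z)-3-iodo-2-methylprop-2-en-1-ol
Product: 13 (2R,6R)-2-[(3Z)-5-hydroxy-4-methylpent-3-en-1-yl]-6-(prop-2-en-1-yl)heptane-1,7-diyl diacetate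
Conditions: NiBr2·glyme (10 mol %), 4,4'-di-tert-butyl-2,2'-bipyridine (10 mol %), Zn dust (2.5 equiv), NaI (25 mol %), 12 (1.5 equiv), DMA, 25 °C
Reagents that add atoms: none
Why: Nickel-catalysed reductive cross-electrophile coupling, in which zerovalent nickel adds to the alkenyl iodide and captures the primary alkyl radical formed from the bromide, so the C(sp3)–C(sp2) bond forms with retention of the Z geometry already fixed in 12; the free hydroxyl, the acetates and the remote terminal alkene are tolerated.

Step 7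
Reactants: 13 (2R,6R)-2-[(3Z)-5-hydroxy-4-methylpent-3-en-1-yl]-6-(prop-2-en-1-yl)heptane-1,7-diyl diacetate; 14 3-bromofuran-2(5H)-one
Product: 16 (2R,6R)-2-[(3Z)-5-hydroxy-4-methylpent-3-en-1-yl]-6-[3-(2-oxo-2,5-dihydrofuran-3-yl)propyl]heptane-1,7-diyl diacetate, via alkylborane 15 (not isolated)
Conditions: 9-BBN (2.3 equiv), THF, 0 °C to rt; then H2O, 14 (1.3 equiv), PdCl2(dppf) (5 mol %), AsPh3 (10 mol %), Cs2CO3 (3 equiv), DMF/THF/H2O, rt
Reagents that add atoms: none
Why: Anti-Markovnikov hydroboration is selective for the monosubstituted alkene (the trisubstituted alkene reacts far more slowly and the hydroxyl is held as its borinate), and B-alkyl Suzuki–Miyaura coupling with the α-bromobutenolide under mild carbonate conditions attaches the intact ring and gives the target with both stereocentres unchanged.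

**Compound list**

1 | cycloheptene | C1CCC=CCC1 | starting material
2 | cycloheptene ozonide (8,9,10-trioxabicyclo[5.2.1]decane) | C1CCC2OOC(CC1)O2 | intermediate
3 | heptanedial | O=CCCCCCC=O | intermediate
4 | allyltrimethylsilane (trimethyl(prop-2-en-1-yl)silane) | C=CC[Si](C)(C)C | starting material
5 | (2R)-2-(prop-2-en-1-yl)heptanedial | O=C[C@@H](CC=C)CCCCC=O | intermediate
6 | (2R,6R)-2,6-bis(prop-2-en-1-yl)heptanedial | O=C[C@@H](CC=C)CCC[C@H](CC=C)C=O | intermediate
7 | (2R,6R)-2,6-bis(prop-2-en-1-yl)heptane-1,7-diol | OC[C@@H](CC=C)CCC[C@H](CC=C)CO | intermediate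
8 | (2R,6R)-2,6-bis(prop-2-en-1-yl)heptane-1,7-diyl diacetate | CC(=O)OC[C@@H](CC=C)CCC[C@H](CC=C)COC(C)=O | intermediate
9 | (2R,6R)-2-(prop-2-en-1-yl)-6-(1,2,4-trioxolan-3-ylmethyl)heptane-1,7-diyl diacetate (ozonide carbon unassigned) | CC(=O)OC[C@@H](CC=C)CCC[C@H](CC1OOCO1)COC(C)=O | intermediate
10 | (2R,6R)-2-(2-hydroxyethyl)-6-(prop-2-en-1-yl)heptane-1,7-diyl diacetate | CC(=O)OC[C@@H](CC=C)CCC[C@H](CCO)COC(C)=O | intermediate
11 | (2R,6R)-2-(2-bromoethyl)-6-(prop-2-en-1-yl)heptane-1,7-diyl diacetate | CC(=O)OC[C@@H](CC=C)CCC[C@H](CCBr)COC(C)=O | intermediate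
12 | (2Z)-3-iodo-2-methylprop-2-en-1-ol | I/C=C(/C)CO | starting material
13 | (2R,6R)-2-[(3Z)-5-hydroxy-4-methylpent-3-en-1-yl]-6-(prop-2-en-1-yl)heptane-1,7-diyl diacetate | CC(=O)OC[C@@H](CC=C)CCC[C@H](CC/C=C(/C)CO)COC(C)=O | intermediate
14 | 3-bromofuran-2(5H)-one | O=C1OCC=C1Br | starting material
15 | 9-BBN adduct of 13 (primary C–B bond at the former alkene terminus, allylic oxygen as 9-BBN borinate) | CC(=O)OC[C@@H](CCCB1C2CCCC1CCC2)CCC[C@H](CC/C=C(/C)COB1C2CCCC1CCC2)COC(C)=O | intermediate
16 | (2R,6R)-2-[(3Z)-5-hydroxy-4-methylpent-3-en-1-yl]-6-[3-(2-oxo-2,5-dihydrofuran-3-yl)propyl]heptane-1,7-diyl diacetate (CNP0139404.2) | CC(=O)OC[C@@H](CCCC1=CCOC1=O)CCC[C@H](CC/C=C(/C)CO)COC(C)=O | target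

**Step count and risks**

Total steps: 7. Longest linear sequence: 7 steps (1 to 16).

The three steps most likely to fail are steps 2, 6 and 7.

Step 2: the two-fold SOMO allylation has not been run on a 1,7-dialdehyde, and amine-catalysed intramolecular aldol cyclisation of 3 or a stalled second allylation can compete. The fallback sets out from 3 and comes back at 8, treating one aldehyde at a time. Mono-acetalisation of 3 (HC(OMe)3, 1 equiv, montmorillonite K-10, CH2Cl2; statistical, 3 and bis-acetal recycled) gives 7,7-dimethoxyheptanal F1. A single SOMO allylation with 4 under the step 2 conditions gives (2R)-7,7-dimethoxy-2-(prop-2-en-1-yl)heptanal F2, which is reduced without isolation (NaBH4) to (2R)-7,7-dimethoxy-2-(prop-2-en-1-yl)heptan-1-ol F3. Acetylation (Ac2O, pyridine, DMAP) gives (2R)-7,7-dimethoxy-2-(prop-2-en-1-yl)heptyl acetate F4, and mild hydrolysis (PPTS, acetone/H2O) frees (2R)-7-oxo-2-(prop-2-en-1-yl)heptyl acetate F5. A second SOMO allylation with the same catalyst gives (2R,6R)-6-formyl-2-(prop-2-en-1-yl)non-8-en-1-yl acetate F6, NaBH4 reduction gives (2R,6R)-6-(hydroxymethyl)-2-(prop-2-en-1-yl)non-8-en-1-yl acetate F7, and acetylation returns 8.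

Step 6: the reductive coupling joins an unactivated primary bromide to a hindered, hydroxyl-bearing alkenyl iodide; homocoupling or loss of the bromide by reduction are the likely failures. The fallback sets out from 11 and comes back at 13, replacing the radical coupling by a polar Negishi coupling. Zinc insertion (Zn dust, LiCl, cat. I2, THF, 50 °C) gives the alkylzinc bromide (2R,6R)-2-[2-(bromozincio)ethyl]-6-(prop-2-en-1-yl)heptane-1,7-diyl diacetate F8, which is added slowly to 12 with Pd(OAc)2 and SPhos in THF at 25 °C (conditions that tolerate a free hydroxyl) to give 13 with retention of the Z geometry.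

Step 7: 3-bromofuran-2(5H)-one is base-sensitive and the alkylborane carries a borinate, so the Suzuki coupling may give low conversion. The fallback sets out from 13 and comes back at 16, building the butenolide ring in place instead of importing it. A ruthenium-catalysed Alder-ene coupling (CpRu(cod)Cl, MeOH, reflux) of the allyl group of 13 with bought methyl 4-hydroxybut-2-ynoate (COC(=O)C#CCO) forms the C–C bond at the alkynoate α-carbon and lactonises to (2R,6R)-2-[(3Z)-5-hydroxy-4-methylpent-3-en-1-yl]-6-[(1E)-3-(2-oxo-2,5-dihydrofuran-3-yl)prop-1-en-1-yl]heptane-1,7-diyl diacetate F9. Selective hydrogenation of its disubstituted alkene (H2, RhCl(PPh3)3, benzene/EtOH) gives 16.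

**Further compounds**

F1 | step 2 | 7,7-dimethoxyheptanal | COC(OC)CCCCCC=O
F2 | step 2 | (2R)-7,7-dimethoxy-2-(prop-2-en-1-yl)heptanal | O=C[C@@H](CC=C)CCCCC(OC)OC
F3 | step 2 | (2R)-7,7-dimethoxy-2-(prop-2-en-1-yl)heptan-1-ol | OC[C@@H](CC=C)CCCCC(OC)OC
F4 | step 2 | (2R)-7,7-dimethoxy-2-(prop-2-en-1-yl)heptyl acetate | CC(=O)OC[C@@H](CC=C)CCCCC(OC)OC
F5 | step 2 | (2R)-7-oxo-2-(prop-2-en-1-yl)heptyl acetate | CC(=O)OC[C@@H](CC=C)CCCCC=O
F6 | step 2 | (2R,6R)-6-formyl-2-(prop-2-en-1-yl)non-8-en-1-yl acetate | CC(=O)OC[C@@H](CC=C)CCC[C@H](CC=C)C=O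
F7 | step 2 | (2R,6R)-6-(hydroxymethyl)-2-(prop-2-en-1-yl)non-8-en-1-yl acetate | CC(=O)OC[C@@H](CC=C)CCC[C@H](CC=C)CO
F8 | step 6 | (2R,6R)-2-[2-(bromozincio)ethyl]-6-(prop-2-en-1-yl)heptane-1,7-diyl diacetate | CC(=O)OC[C@@H](CC=C)CCC[C@H](CC[Zn]Br)COC(C)=O
F9 | step 7 | (2R,6R)-2-[(3Z)-5-hydroxy-4-methylpent-3-en-1-yl]-6-[(1E)-3-(2-oxo-2,5-dihydrofuran-3-yl)prop-1-en-1-yl]heptane-1,7-diyl diacetate | CC(=O)OC[C@@H](/C=C/CC1=CCOC1=O)CCC[C@H](CC/C=C(/C)CO)COC(C)=O
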